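I nearly scaled the rate with c(precatalyst), and that was the pitfall. The flasks differ in precatalyst, and the solid reagent starts undissolved.

| setting | cedar | elm | flask |
|---|---|---|---|
| left-handed substrate | 13 mM | 13 mM | 13 mM |
| right-handed substrate | 13 mM | 13 mM | 13 mM |
| solid reagent | 19.5 mM | 19.5 mM | 19.5 mM |
| protic impurity | 13 mM | 13 mM | 13.0 mM |
| precatalyst | 0.41 mM | 1.6 mM | 0.81 mM |
| remark | run made earlier | run made earlier |  |
| time |  |  | 8.0 d |

| run | time / d | right-handed substrate / % | left-handed substrate / % |
|---|---|---|---|
| cedar | 1.67 | 51 | 20 |
| cedar | 3.00 | 48 | 9 |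
| cedar | 5.00 | 48 | 4 |
| cedar | 6.00 | 47 | 1 |
| cedar | 8.00 | 46 | 1 |
| cedar | 10.0 | 47 | 2 |
| elm | 0.833 | 49 | 30 |
| elm | 1.25 | 50 | 15 |
| elm | 2.00 | 48 | 4 |
| elm | 4.00 | 46 | 0 |
| elm | 6.00 | 44 | 0 |
| elm | 10.0 | 48 | 1 |

(each reading ± 1.5 percentage points)

* whether the excess of right-handed substrate over left-handed substrate among what is left of the two reaches 80% by 8.0 d (no / yes)
* the highest excess of right-handed substrate over left-handed substrate among what is left of the two up to 8.0 d

- catalyst is single-handed; left-handed substrate and right-handed substrate are mirror images of each other, charged as a racemate, each of them at the stated concentration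
- as a solid, counted per litre of solution: solid reagent
- at the start none of the solid reagent is in solution

Elm held 3.90 times the c(precatalyst) of cedar. Yet elm used left-handed substrate at 7.28 mM d⁻¹ up to 1.25 d, and cedar at 4.67 mM d⁻¹ up to 1.67 d. That is just 1.56 times cedar's rate.

So I looked at a concentration that catalyst does not make: dissolved solid reagent. Elm's stretch between 0.833 d and 1.25 d read 9.35 mM d⁻¹, faster than its mean up to 1.25 d. I called this reading the feed, my estimate of the highest rate at which dissolving solid reagent can serve the left-handed substrate, counting one reagent per substrate. I took dissolving as the rate-limiting step of that stretch in elm, with an order near zero in substrate.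

For the flask, the wanted excess needs 11.6 mM of left-handed substrate used, with the right-handed substrate intact. At the feed that takes 1.24 d, my lower estimate. Cedar, with less precatalyst, read 84.6% at 5.00 d, my upper estimate. I expected the crossing between them, inside 8.0 d. This window gave me no top.

The forecast said yes, with a top of 99%, holding that “the rate scales roughly with precatalyst”. There I parted from it, though not on the answer.

The flask gave yes and a top of 99.8%, crossing at 2.41 d.

    solid reagent ⇌ partner, rate k1*(cs1 - [partner]) while solid is left; crystals form when [partner] > cs1 (solubility = 4.60 mM, k = 0.00140 min⁻¹)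
    partner + catalyst + left-handed substrate → catalyst + left-handed product (k = 620 M⁻² min⁻¹)
    partner + protic impurity → quenched reagent (k = 0.0400 M⁻¹ min⁻¹)
    partner + catalyst + right-handed substrate → catalyst + right-handed product (k = 5.20 M⁻² min⁻¹)
    precatalyst → catalyst (k = 0.0600 min⁻¹)

By 0.800 d the flask had dissolved 6.17 mM of solid reagent, against 7.48 mM at the feed, and at 1.31 d the flask made partner 1.11 times as fast as it used it up, each step taken net. Cedar, the second flask, read 7.80 mM of left-handed substrate used by 1.67 d, half of the 15.6 mM reckoned at the feed.

All runs were computed for substances that don't exist; the scatter is artificial.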